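Time first: this flask is read at 4.0 h, but with less free catalyst than either run, so I do not read it straight off the time axis.

the same everywhere: left-handed substrate 0.19 M; right-handed substrate 0.19 M; racemization catalyst 2 mol%
- Sunday's: reagent 2.2 equiv; free catalyst 3.5 mol%; run made earlier
- Thursday's: reagent 2.2 equiv; free catalyst 5.5 mol%; run made earlier
- flask: reagent 2.20 equiv; free catalyst 2.5 mol%; time 4.0 h

| run | time / h | left-handed product / % | right-handed product / % |
|---|---|---|---|
| Sunday's | 0.417 | 43 | 29 |
| Sunday's | 1.33 | 49 | 36 |
| Sunday's | 2.00 | 50 | 43 |
| Sunday's | 3.00 | 51 | 40 |
| Sunday's | 5.00 | 47 | 47 |
| Thursday's | 0.417 | 48 | 30 |
| Thursday's | 0.667 | 50 | 36 |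
| Thursday's | 1.33 | 53 | 38 |
| Thursday's | 2.50 | 52 | 45 |
| Thursday's | 5.00 | 50 | 53 |

(standard deviation of a reading: 2 percentage points)

- free catalyst is single-handed; left-handed substrate and right-handed substrate are mirror images of each other, charged as a racemate, each of them at the stated concentration
- an excess is the difference of the two amounts in percent of their sum
- an excess is below zero if the other one leads

- left-handed product and right-handed product together, in percent of the left-handed substrate and right-handed substrate charged together, at 4.0 h
- excess of left-handed product over right-handed product in the product at 4.0 h
- whether the exchange between left-handed substrate and right-handed substrate keeps pace with the reaction: how far the product's excess at 4.0 h gets from its value without exchange to its value with instant exchange (above 80% keeps pace, below 20% hardly takes part, else lags behind)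

What do you follow? The fraction of each substrate left, not the product made. Each substrate is half of the joint charge, so its fraction left is one minus its product's share of that part.

Why left and not made? Suppose there is no exchange, both substrates meet the same reagent and free catalyst, and each is used at a rate proportional to its own concentration. Then the logarithm of each fraction left runs on one shared clock, scaled by that substrate's own constant. However the clock slows, the ratio of the two logarithms stays put.

Which reading gives it? Sunday's first: it leaves 14.0% of the left-handed substrate and 42.0% of the right-handed, so the ratio reads 2.27. That is the selectivity factor, the logarithm of the fraction of left-handed substrate left over that of the right-handed.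

Why not Thursday's first? It leaves 2 percentage points of the joint charge as left-handed substrate, with a scatter of 2 points, and no ratio comes from that.

And this flask? Its 2.5 mol% over 4.0 h matches Sunday's 3.5 mol% over 3.00 h in catalyst × time, so I take that reading's 40% of right-handed product. That leaves 20.0% of the right-handed substrate, and raising this to the selectivity factor leaves 2.61% of the left-handed. My reckoning for the flask is a yield of 88.7% and an excess of 9.81%.

Now the weak spot: what if exchange runs? Instant exchange holds the substrates racemic, so the products form in the ratio of the selectivity factor, with an excess of 38.8%. The 20% mark on the way there is 15.6%, and Sunday's reading at that catalyst × time shows 12.1%, lower. But exchange runs on hours at the same 2 mol% of racemization catalyst, and the flask has 1.33 times Sunday's hours. Stretching the reading's gap above my excess by that factor gives 12.8%, still lower, so I say exchange hardly takes part.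

The forecast, resting on “Plotting both runs against catalyst × time gives one common curve”, says 91%, 10% and hardly takes part; my yield is lower. For instant exchange it puts the excess at roughly 45 to 55, and I put it at 38.8%.

The flask gives 94.7% with an excess of 7.70%, and the exchange hardly takes part, getting 5.3% of the way.

    reagent + free catalyst + left-handed substrate → free catalyst + left-handed product (k = 0.900 M⁻² s⁻¹)
    reagent + free catalyst + right-handed substrate → free catalyst + right-handed product (k = 0.340 M⁻² s⁻¹)
    left-handed substrate + racemization catalyst ⇌ right-handed substrate + racemization catalyst, rate k3*[racemization catalyst]*[left-handed substrate] forward; the back reaction follows from the equilibrium constant (k = 0.00270 M⁻¹ s⁻¹)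
    reagent ⇌ dormant form (K = 0.290, k = 1.30 × 10⁻⁵ s⁻¹)

At 4.0 h this flask keeps 9.8% of its right-handed substrate; raised to the selectivity factor that gives 0.513%, and 0.82% of the left-handed substrate stands there. A neighbour charged with 0.550 equiv of reagent keeps 81% of its right-handed substrate, so the same power gives 62.0%, and that neighbour holds 65% of its left-handed substrate.

The data were generated by integration from invented constants; scatter was added.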